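**Strategy.** The route rests on disconnecting C7–C8: C7 is the methyl-bearing sp2 carbon of the (6E) trisubstituted alkene, C8 the first carbon of the two-carbon tether to C1 of the 2,6,6-trimethylcyclohexene ring. A Zweifel olefination forges this bond and fixes the 6E geometry in one operation: the (6Z)-alkenyllithium from an iodo-Wittig-derived nine-carbon iodo alcohol adds to the pinacol boronate of the ring fragment, and iodine-induced 1,2-migration followed by anti elimination inverts the alkene. The step exploits the junction of an alkene carbon (C7 of C6=C7) with an unhindered primary carbon (C8). The ring stereocentre arises from a CBS reduction relayed by Johnson–Claisen rearrangement; oleoylation finishes the synthesis.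

Key step: step 9

Remark: chain atoms are numbered C1 (the CH2O carbon) to C9 along the nonadienyl chain and ring atoms C1 to C6 as in the name of 18; compounds 1, 8 and 17 are taken to be purchased.

Step 1
Reactants: 1 2,4,4-trimethylcyclohex-2-en-1-one
Product: 2 (1R)-2,4,4-trimethylcyclohex-2-en-1-ol
Conditions: (S)-Me-CBS oxazaborolidine (from (S)-diphenylprolinol, 10 mol%), catecholborane, toluene, −78 °C; aq. NaOH work-up
Reagents that add atoms: none
Why: Corey–Bakshi–Shibata reduction, in which the enone should bind the (S)-oxazaborolidine with its alkenyl arm as the large group, so that 1,2-hydride delivery gives the (1R) allylic alcohol.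

Step 2
Reactants: 2 (1R)-2,4,4-trimethylcyclohex-2-en-1-ol
Product: 4 ethyl 2-[(1S)-2,6,6-trimethylcyclohex-2-en-1-yl]acetate, via ketene acetal 3 (not isolated)
Conditions: MeC(OEt)3 (excess), EtCO2H (cat.), 140 °C, EtOH distilled off
Reagents that add atoms: triethyl orthoacetate CCOC(C)(OCC)OCC
Why: Johnson–Claisen (orthoester) rearrangement, in which the [3,3] shift is suprafacial across the ring, so the C–O stereocentre of 2 should be relayed to ring carbon C1 as (S) while the alkene moves to C2=C3.

Step 3
Reactants: 4 ethyl 2-[(1S)-2,6,6-trimethylcyclohex-2-en-1-yl]acetate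
Product: 5 2-[(1S)-2,6,6-trimethylcyclohex-2-en-1-yl]ethan-1-ol
Conditions: LiAlH4, Et2O, 0 °C
Reagents that add atoms: none
Why: Hydride reduction of an ester to the primary alcohol, which should leave the isolated trisubstituted alkene and the non-epimerisable stereocentre untouched.

Step 4
Reactants: 5 2-[(1S)-2,6,6-trimethylcyclohex-2-en-1-yl]ethan-1-ol
Product: 6 (6S)-6-(2-iodoethyl)-1,5,5-trimethylcyclohex-1-ene
Conditions: PPh3, I2, imidazole, CH2Cl2, 0 to 23 °C
Reagents that add atoms: iodine [I][I]
Why: Appel-type iodination, an SN2 displacement of the oxyphosphonium at the primary carbon that does not involve the stereocentre.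

Step 5
Reactants: 6 (6S)-6-(2-iodoethyl)-1,5,5-trimethylcyclohex-1-ene
Product: 7 4,4,5,5-tetramethyl-2-{2-[(1S)-2,6,6-trimethylcyclohex-2-en-1-yl]ethyl}-1,3,2-dioxaborolane
Conditions: B2pin2, CuI (10 mol%), PPh3 (13 mol%), LiOMe, DMF, 23 °C
Reagents that add atoms: bis(pinacolato)diboron CC1(C)OB(OC1(C)C)B1OC(C)(C)C(C)(C)O1
Why: Copper-catalysed borylation of a primary alkyl iodide with a diboron reagent, mild enough that the ring alkene and stereocentre should be unaffected.

Step 6
Reactants: 8 geranyl acetate
Product: 10 (2E)-3-methyl-6-oxohex-2-en-1-yl acetate, via ozonide 9 (not isolated)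
Conditions: O3 (1 equiv), CH2Cl2, −78 °C; then Me2S, −78 to 23 °C
Reagents that add atoms: ozone [O-][O+]=O
Why: Chemoselective ozonolysis with reductive work-up, in which the electron-rich C6=C7 alkene should react faster than the C2=C3 alkene deactivated by the allylic acetate.

Step 7
Reactants: 10 (2E)-3-methyl-6-oxohex-2-en-1-yl acetate
Product: 11 (2E,6Z)-7-iodo-3-methylocta-2,6-dien-1-yl acetate
Conditions: EtPPh3I, n-BuLi, THF, 23 °C; I2, −78 °C; NaN(SiMe3)2, −78 to −20 °C; then 10, −78 to 23 °C
Reagents that add atoms: ethyltriphenylphosphonium iodide CC[P+](c1ccccc1)(c1ccccc1)c1ccccc1.[I-]; iodine [I][I]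
Why: Stork–Zhao variant of the Wittig olefination, in which the non-stabilised alpha-iodo ylide should add under kinetic control to give the (6Z)-iodoalkene (iodine cis to C5) while the acetate survives at low temperature.

Step 8
Reactants: 11 (2E,6Z)-7-iodo-3-methylocta-2,6-dien-1-yl acetate
Product: 12 (2E,6Z)-7-iodo-3-methylocta-2,6-dien-1-ol
Conditions: K2CO3 (cat.), MeOH, 0 to 23 °C
Reagents that add atoms: none
Why: Base-catalysed transesterification (methanolysis) of the acetate, to which the alkenyl iodide and both alkene geometries should be inert.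

Step 9
Reactants: 12 (2E,6Z)-7-iodo-3-methylocta-2,6-dien-1-ol; 7 4,4,5,5-tetramethyl-2-{2-[(1S)-2,6,6-trimethylcyclohex-2-en-1-yl]ethyl}-1,3,2-dioxaborolane
Product: 16 (2E,6E)-3,7-dimethyl-9-[(1S)-2,6,6-trimethylcyclohex-2-en-1-yl]nona-2,6-dien-1-ol, via dilithio species 13 (not isolated), via boronate complex 14 (not isolated), via iodoboronate 15 (not isolated)
Conditions: 12, t-BuLi (3.1 equiv), Et2O, −78 °C; 7, THF, −78 °C; I2, THF, −78 °C; NaOMe, MeOH, −78 to 23 °C; aq. Na2S2O3
Reagents that add atoms: none
Why: Zweifel olefination, a boron 1,2-metallate rearrangement: O-deprotonation and iodine–lithium exchange on 12 give the configurationally stable alkenyllithium 13, which adds to boron of 7 to form boronate complex 14. Iodine activates the C6=C7 bond of 14 as an iodonium ion, and the primary alkyl carbon C8 migrates from boron to C7 anti to the new C6–I bond, creating the C7–C8 bond in 15. Methoxide then triggers anti elimination of boron and iodide, so the geometry is inverted overall: the alkenyl boronate with boron cis to C5 should give the (6E) alkene with C8 trans to C5. No ring is closed and no stereocentre is created; the C6=C7 geometry is controlled by the stereospecific anti-migration/anti-elimination sequence, and ring stereocentre C1 is remote and untouched. The step needs chemoselective iodination of one alkene among three, secured because only C6=C7 carries the electron-releasing anionic boronate, and exclusive carbon migration, secured because the pinacol oxygens do not migrate. The hydroxyl is carried as its lithium alkoxide, which should remain a spectator.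

Step 10
Reactants: 16 (2E,6E)-3,7-dimethyl-9-[(1S)-2,6,6-trimethylcyclohex-2-en-1-yl]nona-2,6-dien-1-ol; 17 oleoyl chloride
Product: 18 (2E,6E)-3,7-dimethyl-9-[(1S)-2,6,6-trimethylcyclohex-2-en-1-yl]nona-2,6-dien-1-yl (9Z)-octadec-9-enoate
Conditions: Et3N, DMAP (cat.), CH2Cl2, 0 to 23 °C
Reagents that add atoms: none
Why: DMAP-catalysed acylation of a primary allylic alcohol by an acid chloride (nucleophilic catalysis), which should not isomerise any of the four alkenes.

**Compound list**

1 | 2,4,4-trimethylcyclohex-2-en-1-one | CC1=CC(C)(C)CCC1=O | starting material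
2 | (1R)-2,4,4-trimethylcyclohex-2-en-1-ol | O[C@@H]1CCC(C)(C)C=C1C | intermediate
3 | (1R)-1-[(1-ethoxyethenyl)oxy]-2,4,4-trimethylcyclohex-2-ene (mixed ketene acetal) | C=C(OCC)O[C@@H]1CCC(C)(C)C=C1C | intermediate
4 | ethyl 2-[(1S)-2,6,6-trimethylcyclohex-2-en-1-yl]acetate | CCOC(=O)C[C@@H]1C(C)=CCCC1(C)C | intermediate
5 | 2-[(1S)-2,6,6-trimethylcyclohex-2-en-1-yl]ethan-1-ol | OCC[C@@H]1C(C)=CCCC1(C)C | intermediate
6 | (6S)-6-(2-iodoethyl)-1,5,5-trimethylcyclohex-1-ene | ICC[C@@H]1C(C)=CCCC1(C)C | intermediate
7 | 4,4,5,5-tetramethyl-2-{2-[(1S)-2,6,6-trimethylcyclohex-2-en-1-yl]ethyl}-1,3,2-dioxaborolane | CC1(C)OB(CC[C@@H]2C(C)=CCCC2(C)C)OC1(C)C | intermediate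
8 | geranyl acetate [(2E)-3,7-dimethylocta-2,6-dien-1-yl acetate] | CC(=O)OC/C=C(\C)CCC=C(C)C | starting material
9 | (2E)-5-(5,5-dimethyl-1,2,4-trioxolan-3-yl)-3-methylpent-2-en-1-yl acetate (secondary ozonide) | CC(=O)OC/C=C(\C)CCC1OOC(C)(C)O1 | intermediate
10 | (2E)-3-methyl-6-oxohex-2-en-1-yl acetate | CC(=O)OC/C=C(\C)CCC=O | intermediate
11 | (2E,6Z)-7-iodo-3-methylocta-2,6-dien-1-yl acetate | CC(=O)OC/C=C(\C)CC/C=C(/C)I | intermediate
12 | (2E,6Z)-7-iodo-3-methylocta-2,6-dien-1-ol | OC/C=C(\C)CC/C=C(/C)I | intermediate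
13 | dilithio species from 12: lithium alkoxide with lithium in place of iodine at C7, lithium cis to C5 | [Li]OC/C=C(\C)CC/C=C(/C)[Li] | intermediate
14 | lithium boronate complex of 13 and 7: tetracoordinate pinacol boronate carrying the C8 alkyl group and the C7 alkenyl group, boron cis to C5 | [Li+].[Li]OC/C=C(\C)CC/C=C(/C)[B-]1(CC[C@@H]2C(C)=CCCC2(C)C)OC(C)(C)C(C)(C)O1 | intermediate
15 | beta-iodo boronic ester (lithium alkoxide): iodine at C6, boron and the new C7–C8 bond at C7, C6–I anti to C7–C8; one of the two C6/C7 diastereomers drawn, both should converge on 16 | [Li]OC/C=C(\C)CC[C@H]([C@](C)(CC[C@@H]2C(C)=CCCC2(C)C)B1OC(C)(C)C(C)(C)O1)I | intermediate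
16 | (2E,6E)-3,7-dimethyl-9-[(1S)-2,6,6-trimethylcyclohex-2-en-1-yl]nona-2,6-dien-1-ol | OC/C=C(\C)CC/C=C(\C)CC[C@@H]1C(C)=CCCC1(C)C | intermediate
17 | oleoyl chloride [(9Z)-octadec-9-enoyl chloride] | CCCCCCCC/C=C\CCCCCCCC(Cl)=O | starting material
18 | (2E,6E)-3,7-dimethyl-9-[(1S)-2,6,6-trimethylcyclohex-2-en-1-yl]nona-2,6-dien-1-yl (9Z)-octadec-9-enoate | CCCCCCCC/C=C\CCCCCCCC(=O)OC/C=C(\C)CC/C=C(\C)CC[C@@H]1C(C)=CCCC1(C)C | target

**Totals.** Total step count: 10. Longest linear sequence: 7 steps (steps 1 to 5, 9 and 10).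

**Steps most likely to fail**

1. Step 9 (key step). The dilithio species may add incompletely to boron, and the allylic alkoxide may be oxidised by iodine through a hypoiodite. Iodination could also pass through an open cation at C7, so that the anti migration is no longer stereospecific and 6E/6Z mixtures form. The fallback is a stereoretentive B-alkyl Suzuki–Miyaura coupling of a (6E)-iodide; it sets out from 10 and 6 and comes back at 16. Aldehyde 10 would be homologated under Ohira–Bestmann conditions (dimethyl (1-diazo-2-oxopropyl)phosphonate, K2CO3, MeOH; the acetate is methanolysed in the same pot) to (2E)-3-methylhept-2-en-6-yn-1-ol F1. Its dianion (n-BuLi, THF, −78 °C) would be C-methylated with MeI to (2E)-3-methyloct-2-en-6-yn-1-ol F2. Hydrozirconation with excess Cp2Zr(H)Cl under equilibrating conditions (the first equivalent is consumed by the hydroxyl), then I2, should give (2E,6E)-7-iodo-3-methylocta-2,6-dien-1-ol F3 by syn addition with zirconium on the methyl-bearing carbon. Iodide 6 would be converted by lithium–iodine exchange (t-BuLi) and trapping with B-methoxy-9-BBN into the lithium B-alkyl-B-methoxy-9-BBN borate F4. Coupling of F4 with F3 (Pd(dppf)Cl2, AsPh3, Cs2CO3, DMF/H2O, 23 °C) should proceed with retention to give 16.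

2. Step 7. The alpha-iodo ylide may lose iodine or be consumed by side reactions before it meets the aldehyde, and the kinetic Z-selectivity may erode, so that throughput and isomeric purity fall. The fallback is a stepwise Negishi construction at C7; it sets out from 10 and 6 and comes back at 16. Aldehyde 10 would be converted (PPh3, BrCCl3, MeCN) into (2E)-7,7-dichloro-3-methylhepta-2,6-dien-1-yl acetate F5. Iodide 6 would give {2-[(1S)-2,6,6-trimethylcyclohex-2-en-1-yl]ethyl}zinc iodide F6 by zinc insertion (Zn, LiCl, THF). A Pd(DPEphos)Cl2-catalysed trans-selective Negishi monoalkylation should replace the chlorine trans to C5 and give (2E,6Z)-7-chloro-3-methyl-9-[(1S)-2,6,6-trimethylcyclohex-2-en-1-yl]nona-2,6-dien-1-yl acetate F7, which already holds the C7–C8 bond. Methylation with retention (Me2Zn, Pd(P(t-Bu)3)2) would give (2E,6E)-3,7-dimethyl-9-[(1S)-2,6,6-trimethylcyclohex-2-en-1-yl]nona-2,6-dien-1-yl acetate F8, and methanolysis (K2CO3, MeOH) would return 16.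

3. Step 2. The [3,3] shift must form a bond at the ring carbon next to the quaternary centre and may be slow, so that acid-promoted dehydration or ionisation of the allylic alcohol competes and lowers yield and enantiomeric purity. The fallback is an Ireland–Claisen rearrangement run under basic conditions at lower temperature; it sets out from 2 and comes back at 5. Alcohol 2 would be acetylated (Ac2O, pyridine, DMAP) to (1R)-2,4,4-trimethylcyclohex-2-en-1-yl acetate F9. Enolisation and silylation (LiN(i-Pr)2, Me3SiCl, THF, −78 °C) would give the trimethylsilyl ketene acetal F10. This should rearrange suprafacially on warming to 60 °C and give, after hydrolytic work-up, 2-[(1S)-2,6,6-trimethylcyclohex-2-en-1-yl]acetic acid F11. LiAlH4 would reduce F11 to 5.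

Further compounds
F1 | step 9 | (2E)-3-methylhept-2-en-6-yn-1-ol | OC/C=C(\C)CCC#C
F2 | step 9 | (2E)-3-methyloct-2-en-6-yn-1-ol | OC/C=C(\C)CCC#CC
F3 | step 9 | (2E,6E)-7-iodo-3-methylocta-2,6-dien-1-ol | OC/C=C(\C)CC/C=C(\C)I
F4 | step 9 | lithium B-methoxy-B-{2-[(1S)-2,6,6-trimethylcyclohex-2-en-1-yl]ethyl}-9-borabicyclo[3.3.1]nonane borate | [Li+].CO[B-]1(CC[C@@H]2C(C)=CCCC2(C)C)C2CCCC1CCC2
F5 | step 7 | (2E)-7,7-dichloro-3-methylhepta-2,6-dien-1-yl acetate | CC(=O)OC/C=C(\C)CCC=C(Cl)Cl
F6 | step 7 | {2-[(1S)-2,6,6-trimethylcyclohex-2-en-1-yl]ethyl}zinc iodide | I[Zn]CC[C@@H]1C(C)=CCCC1(C)C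
F7 | step 7 | (2E,6Z)-7-chloro-3-methyl-9-[(1S)-2,6,6-trimethylcyclohex-2-en-1-yl]nona-2,6-dien-1-yl acetate | CC(=O)OC/C=C(\C)CC/C=C(\Cl)CC[C@@H]1C(C)=CCCC1(C)C
F8 | step 7 | (2E,6E)-3,7-dimethyl-9-[(1S)-2,6,6-trimethylcyclohex-2-en-1-yl]nona-2,6-dien-1-yl acetate | CC(=O)OC/C=C(\C)CC/C=C(\C)CC[C@@H]1C(C)=CCCC1(C)C
F9 | step 2 | (1R)-2,4,4-trimethylcyclohex-2-en-1-yl acetate | CC(=O)O[C@@H]1CCC(C)(C)C=C1C
F10 | step 2 | (1R)-2,4,4-trimethyl-1-{[1-(trimethylsilyloxy)ethenyl]oxy}cyclohex-2-ene | C=C(O[Si](C)(C)C)O[C@@H]1CCC(C)(C)C=C1C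
F11 | step 2 | 2-[(1S)-2,6,6-trimethylcyclohex-2-en-1-yl]acetic acid | OC(=O)C[C@@H]1C(C)=CCCC1(C)C
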